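**Plan**

1. Numbering used below (halimane type): C4 = C(CH3)(CO2H), C5 = ring-fusion CH, C10=C1 = ring A alkene, C9 = C(CH3)(side chain), C8 = CH(CH3), C11–C15 = side chain; ring A = C1–C5 + C10, ring B = C5–C10.
2. Retrosynthesis: acetates and C18 methyl ester off; the 13,14-diol comes from anti opening of the (13R,14R)-epoxide of the 13E allylic alcohol; the side chain comes from a C9 allyl group via a terminal alkyne; a helper oxygen is put on C3; ring A is then cut at C1–C2 and C4–C5.
3. Enabling feature: in ring A, C1=C10–C5 is an allyl unit whose termini are the carbonyl carbon and the β-carbon of a ring-B cyclohexenecarbaldehyde, and C2/C4 are the γ/α carbons of a β-keto ester once C3 carries a temporary ketone. A 1,3-dielectrophile therefore meets a 1,3-dinucleophile in a [3+3] union.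
4. Forward order: ring B with C8 and C9; ring A in one operation; removal of the C3 oxygen; side chain growth; epoxidation and opening; ester hydrolysis; acetylation.
5. Stereochemistry: C8 from a chiral copper catalyst, C9 from allylation anti to the C8 methyl, C4/C5 from a chair-like closure under a chiral counteranion, C13/C14 from tartrate-controlled epoxidation with inversion at C13.

Key step: step 5

Remark: each chiral ligand is named as the antipode assumed to give the stated configuration, and in step 5 the disulfonimide antipode that furnishes 10 is the one used; the CIP descriptor at C4 (naphthalene C-1) changes from R to S in step 7 only because the C3 oxygen leaves, the spatial arrangement is unchanged.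

**Step 1**
Reactants: 1 2-methylcyclohex-2-en-1-one
Product: 3 (2S,3R)-2,3-dimethyl-2-(prop-2-en-1-yl)cyclohexan-1-one, via aluminium enolate 2 (not isolated)
Conditions: Me3Al, Cu(OTf)2 (2 mol %), (R)-(1,1′-binaphthalene-2,2′-diyl) N,N-bis[(S)-1-phenylethyl]phosphoramidite (4 mol %), Et2O, −30 °C; then MeLi, THF/HMPA, allyl iodide, −30 °C → rt
Reagents that add atoms: trimethylaluminium C[Al](C)C; allyl iodide C=CCI
Why: Copper-catalysed asymmetric conjugate addition should set C8 (3R), and the enolate should be allylated anti to the new methyl group, which A(1,2) strain holds pseudoaxial, giving the cis-dimethyl quaternary centre C9 (2S).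

**Step 2**
Reactants: 3 (2S,3R)-2,3-dimethyl-2-(prop-2-en-1-yl)cyclohexan-1-one
Product: 4 (5R,6S)-5,6-dimethyl-6-(prop-2-en-1-yl)cyclohex-1-en-1-yl trifluoromethanesulfonate
Conditions: KN(SiMe3)2, THF, −78 °C; PhNTf2, −78 → 0 °C
Reagents that add atoms: N-phenylbis(trifluoromethanesulfonimide) O=S(=O)(N(c1ccccc1)S(=O)(=O)C(F)(F)F)C(F)(F)F
Why: Only one α-carbon of 3 carries hydrogen, so enolate O-sulfonylation should give a single enol triflate.

**Step 3**
Reactants: 4 (5R,6S)-5,6-dimethyl-6-(prop-2-en-1-yl)cyclohex-1-en-1-yl trifluoromethanesulfonate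
Product: 5 (5R,6S)-5,6-dimethyl-6-(prop-2-en-1-yl)cyclohex-1-ene-1-carbaldehyde
Conditions: Pd(PPh3)4 (5 mol %), CO (1 atm), Bu3SnH (slow addition), LiCl, THF, 50 °C
Reagents that add atoms: carbon monoxide [C-]#[O+]
Why: Palladium-catalysed reductive carbonylation (formylation) of the enol triflate should give the enal that holds C1, C10 and C5 without touching the stereocentres.

**Step 4**
Reactants: 6 methyl 2-methyl-3-oxobutanoate
Product: 8 [(1-methoxy-2-methylbuta-1,3-diene-1,3-diyl)bis(oxy)]bis(trimethylsilane), via mono silyl enol ether 7 (not isolated)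
Conditions: Me3SiCl, Et3N, toluene, rt, filtration; then LiN(iPr)2, THF, −78 °C, Me3SiCl
Reagents that add atoms: chlorotrimethylsilane C[Si](C)(C)Cl
Why: Soft enolisation followed by kinetic γ-deprotonation and silylation should give the 1,3-bis(silyloxy)diene, the neutral equivalent of the keto ester dianion (C2 and C4 nucleophilic, C3 oxygen as helper).

**Step 5**
Reactants: 5 (5R,6S)-5,6-dimethyl-6-(prop-2-en-1-yl)cyclohex-1-ene-1-carbaldehyde; 8 [(1-methoxy-2-methylbuta-1,3-diene-1,3-diyl)bis(oxy)]bis(trimethylsilane)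
Product: 11 methyl (1R,5S,6R,8aS)-2-hydroxy-1,5,6-trimethyl-5-(prop-2-en-1-yl)-1,2,3,5,6,7,8,8a-octahydronaphthalene-1-carboxylate (C-2 epimers), via bis-silyl aldol adduct 9 (not isolated), via keto ester 10 (not isolated)
Conditions: 3,3′-bis[3,5-bis(trifluoromethyl)phenyl]-1,1′-binaphthalene-2,2′-disulfonimide (5 mol %, enantiomer as required for 10), toluene, −60 → 0 °C; then MeOH, NaBH4, −40 → 0 °C
Reagents that add atoms: none
Why: Proposed new method: the N-silylated disulfonimide (a silylium Lewis acid paired with a chiral anion) activates the aldehyde of 5, the terminal carbon of 8 adds 1,2 (vinylogous Mukaiyama aldol, C1–C2) to give 9, and the same silylium then removes the allylic silyloxy group of 9 as hexamethyldisiloxane, leaving the C1–C10–C5 allyl cation, which is captured at C5 by the tethered silyl enol ether carbon C4 with release of the silylium (C4–C5). The closest known reaction types are the formal [3+3] cyclisations of 1,3-bis(silyloxy)dienes with 1,3-dielectrophiles under Me3SiOTf or TiCl4 and the disulfonimide-catalysed (vinylogous) Mukaiyama aldol reaction; joining the two under one chiral silylium catalyst is the new element. Ring A closes in a 6-(enolendo)-endo mode through a chair-like transition state in which the C1–C10–C5 allyl unit stays planar. At C4 the diene reacts in its s-trans form, so the ester lies trans to C2 on the C3=C4 enol ether and becomes equatorial, cis to the axial H5, with the methyl group axial; at C5 the ring-B stereocentres bias the two faces of the cation only weakly, so the chiral counteranion is relied on to send C4 to the face cis to the C9 methyl group; the carbinol centre of 9 is transient. The step needs 1,2- over 1,4-addition (C5 is ring-bound and next to the quaternary C9), C- over O-attack, and capture by the enol ether instead of by the terminal alkene (much higher nucleophilicity, six-membered transition state). The β,γ-unsaturated ketone 10 is reduced in the same flask so that the C10=C1 bond cannot move into conjugation; the new C3 carbinol centre is uncontrolled and is removed in step 7.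

**Step 6**
Reactants: 11 methyl (1R,5S,6R,8aS)-2-hydroxy-1,5,6-trimethyl-5-(prop-2-en-1-yl)-1,2,3,5,6,7,8,8a-octahydronaphthalene-1-carboxylate
Product: 12 methyl (1R,5S,6R,8aS)-2-[(1H-imidazole-1-carbothioyl)oxy]-1,5,6-trimethyl-5-(prop-2-en-1-yl)-1,2,3,5,6,7,8,8a-octahydronaphthalene-1-carboxylate
Conditions: 1,1′-thiocarbonyldiimidazole, DMAP (cat.), ClCH2CH2Cl, 70 °C
Reagents that add atoms: 1,1′-thiocarbonyldiimidazole S=C(n1ccnc1)n1ccnc1
Why: Neutral thioacylation of the secondary alcohol should give the radical precursor for a Barton–McCombie deoxygenation without a retro-aldol pathway.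

**Step 7**
Reactants: 12 methyl (1R,5S,6R,8aS)-2-[(1H-imidazole-1-carbothioyl)oxy]-1,5,6-trimethyl-5-(prop-2-en-1-yl)-1,2,3,5,6,7,8,8a-octahydronaphthalene-1-carboxylate
Product: 13 methyl (1S,5S,6R,8aS)-1,5,6-trimethyl-5-(prop-2-en-1-yl)-1,2,3,5,6,7,8,8a-octahydronaphthalene-1-carboxylate
Conditions: Bu3SnH, AIBN (cat.), toluene, 100 °C
Reagents that add atoms: none
Why: Barton–McCombie radical deoxygenation should take out the helper oxygen at C3 under neutral conditions that leave both alkenes and all stereocentres in place.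

**Step 8**
Reactants: 13 methyl (1S,5S,6R,8aS)-1,5,6-trimethyl-5-(prop-2-en-1-yl)-1,2,3,5,6,7,8,8a-octahydronaphthalene-1-carboxylate
Product: 14 methyl (1S,5S,6R,8aS)-5-(3-hydroxypropyl)-1,5,6-trimethyl-1,2,3,5,6,7,8,8a-octahydronaphthalene-1-carboxylate
Conditions: 9-BBN, THF, 0 °C → rt; then NaOH, H2O2, 0 °C
Reagents that add atoms: hydrogen peroxide OO
Why: Hydroboration–oxidation with 9-BBN should touch only the terminal alkene, since the trisubstituted ring alkene next to the quaternary C9 and the ester are inert to this borane.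

**Step 9**
Reactants: 14 methyl (1S,5S,6R,8aS)-5-(3-hydroxypropyl)-1,5,6-trimethyl-1,2,3,5,6,7,8,8a-octahydronaphthalene-1-carboxylate
Product: 15 methyl (1S,5S,6R,8aS)-1,5,6-trimethyl-5-(3-oxopropyl)-1,2,3,5,6,7,8,8a-octahydronaphthalene-1-carboxylate
Conditions: Dess–Martin periodinane, NaHCO3, CH2Cl2, 0 °C → rt
Reagents that add atoms: none
Why: Dess–Martin oxidation should stop cleanly at the aldehyde under buffered conditions.

**Step 10**
Reactants: 15 methyl (1S,5S,6R,8aS)-1,5,6-trimethyl-5-(3-oxopropyl)-1,2,3,5,6,7,8,8a-octahydronaphthalene-1-carboxylate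
Product: 16 methyl (1S,5S,6R,8aS)-5-(but-3-yn-1-yl)-1,5,6-trimethyl-1,2,3,5,6,7,8,8a-octahydronaphthalene-1-carboxylate
Conditions: dimethyl (1-diazo-2-oxopropyl)phosphonate, K2CO3, MeOH, 0 °C → rt
Reagents that add atoms: dimethyl (1-diazo-2-oxopropyl)phosphonate COP(=O)(OC)C(=[N+]=[N-])C(C)=O
Why: Seyferth–Gilbert homologation (Bestmann modification) should turn the aldehyde into the terminal alkyne, adding C14, under conditions too mild for the hindered ester.

**Step 11**
Reactants: 16 methyl (1S,5S,6R,8aS)-5-(but-3-yn-1-yl)-1,5,6-trimethyl-1,2,3,5,6,7,8,8a-octahydronaphthalene-1-carboxylate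
Product: 17 methyl (1S,5S,6R,8aS)-5-[(3E)-5-hydroxy-3-methylpent-3-en-1-yl]-1,5,6-trimethyl-1,2,3,5,6,7,8,8a-octahydronaphthalene-1-carboxylate
Conditions: Me3Al, Cp2ZrCl2 (0.3 equiv), ClCH2CH2Cl, rt; then n-BuLi, THF, −78 °C; (CH2O)n, −78 °C → rt
Reagents that add atoms: trimethylaluminium C[Al](C)C; formaldehyde (as paraformaldehyde) C=O
Why: Negishi zirconium-catalysed carboalumination adds CH3 and Al syn with CH3 on the internal carbon, and the derived alkenyl aluminate should take up formaldehyde with retention, so only the 13E allylic alcohol is expected.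

**Step 12**
Reactants: 17 methyl (1S,5S,6R,8aS)-5-[(3E)-5-hydroxy-3-methylpent-3-en-1-yl]-1,5,6-trimethyl-1,2,3,5,6,7,8,8a-octahydronaphthalene-1-carboxylate
Product: 18 methyl (1S,5S,6R,8aS)-5-{2-[(2R,3R)-3-(hydroxymethyl)-2-methyloxiran-2-yl]ethyl}-1,5,6-trimethyl-1,2,3,5,6,7,8,8a-octahydronaphthalene-1-carboxylate
Conditions: Ti(OiPr)4 (10 mol %), D-(−)-diethyl tartrate (12 mol %), t-BuOOH, 4 Å molecular sieves, CH2Cl2, −20 °C
Reagents that add atoms: tert-butyl hydroperoxide CC(C)(C)OO
Why: Sharpless asymmetric epoxidation with D-(−)-tartrate should give the (13R,14R)-epoxy alcohol under reagent control and reacts only at the allylic alcohol alkene.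

**Step 13**
Reactants: 18 methyl (1S,5S,6R,8aS)-5-{2-[(2R,3R)-3-(hydroxymethyl)-2-methyloxiran-2-yl]ethyl}-1,5,6-trimethyl-1,2,3,5,6,7,8,8a-octahydronaphthalene-1-carboxylate
Product: 20 (1S,5S,6R,8aS)-5-[(3S,4R)-3,4,5-trihydroxy-3-methylpentyl]-1,5,6-trimethyl-1,2,3,5,6,7,8,8a-octahydronaphthalene-1-carboxylic acid, via triol methyl ester 19 (not isolated)
Conditions: aq. HClO4 (cat.), THF, 0 °C; then KOH, MeOH/H2O, 80 °C; HCl to pH 3
Reagents that add atoms: water O; potassium hydroxide [K+].[OH-]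
Why: Acid-catalysed epoxide hydrolysis should open at the tertiary C13 with inversion while C14 keeps its oxygen (13S,14R), and saponification of the equatorial C18 methyl ester follows in the same flask.

**Step 14**
Reactants: 20 (1S,5S,6R,8aS)-5-[(3S,4R)-3,4,5-trihydroxy-3-methylpentyl]-1,5,6-trimethyl-1,2,3,5,6,7,8,8a-octahydronaphthalene-1-carboxylic acid
Product: 21 (1S,5S,6R,8aS)-5-[(3S,4R)-4,5-bis(acetyloxy)-3-hydroxy-3-methylpentyl]-1,5,6-trimethyl-1,2,3,5,6,7,8,8a-octahydronaphthalene-1-carboxylic acid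
Conditions: Ac2O, pyridine, 0 °C → rt; aq. NaHCO3/THF, then pH 3
Reagents that add atoms: acetic anhydride CC(=O)OC(C)=O
Why: Ac2O/pyridine should acetylate the primary and secondary hydroxyls only, since the tertiary C13 hydroxyl does not react without an acyl-transfer catalyst and the mixed anhydride at the carboxyl is hydrolysed on work-up.

**Compound list**

1 | 2-methylcyclohex-2-en-1-one | CC1=CCCCC1=O | starting material
2 | dimethylaluminium (3R)-2,3-dimethylcyclohex-1-en-1-olate | CC1=C(O[Al](C)C)CCC[C@H]1C | intermediate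
3 | (2S,3R)-2,3-dimethyl-2-(prop-2-en-1-yl)cyclohexan-1-one | C=CC[C@]1(C)C(=O)CCC[C@H]1C | intermediate
4 | (5R,6S)-5,6-dimethyl-6-(prop-2-en-1-yl)cyclohex-1-en-1-yl trifluoromethanesulfonate | C=CC[C@]1(C)C(OS(=O)(=O)C(F)(F)F)=CCC[C@H]1C | intermediate
5 | (5R,6S)-5,6-dimethyl-6-(prop-2-en-1-yl)cyclohex-1-ene-1-carbaldehyde | C=CC[C@]1(C)C(C=O)=CCC[C@H]1C | intermediate
6 | methyl 2-methyl-3-oxobutanoate (racemic) | COC(=O)C(C)C(C)=O | starting material
7 | methyl 2-methyl-3-[(trimethylsilyl)oxy]but-2-enoate | COC(=O)C(C)=C(C)O[Si](C)(C)C | intermediate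
8 | [(1-methoxy-2-methylbuta-1,3-diene-1,3-diyl)bis(oxy)]bis(trimethylsilane) | COC(O[Si](C)(C)C)=C(C)C(=C)O[Si](C)(C)C | intermediate
9 | methyl (2Z)-5-[(5R,6S)-5,6-dimethyl-6-(prop-2-en-1-yl)cyclohex-1-en-1-yl]-2-methyl-3,5-bis[(trimethylsilyl)oxy]pent-2-enoate (C-5 epimers) | C=CC[C@]1(C)C(=CCC[C@H]1C)C(O[Si](C)(C)C)C/C(O[Si](C)(C)C)=C(\C)C(=O)OC | intermediate
10 | methyl (1R,5S,6R,8aS)-1,5,6-trimethyl-2-oxo-5-(prop-2-en-1-yl)-1,2,3,5,6,7,8,8a-octahydronaphthalene-1-carboxylate | C=CC[C@]1(C)C2=CCC(=O)[C@](C)(C(=O)OC)[C@H]2CC[C@H]1C | intermediate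
11 | methyl (1R,5S,6R,8aS)-2-hydroxy-1,5,6-trimethyl-5-(prop-2-en-1-yl)-1,2,3,5,6,7,8,8a-octahydronaphthalene-1-carboxylate (C-2 epimers) | C=CC[C@]1(C)C2=CCC(O)[C@](C)(C(=O)OC)[C@H]2CC[C@H]1C | intermediate
12 | methyl (1R,5S,6R,8aS)-2-[(1H-imidazole-1-carbothioyl)oxy]-1,5,6-trimethyl-5-(prop-2-en-1-yl)-1,2,3,5,6,7,8,8a-octahydronaphthalene-1-carboxylate (C-2 epimers) | C=CC[C@]1(C)C2=CCC(OC(=S)n3ccnc3)[C@](C)(C(=O)OC)[C@H]2CC[C@H]1C | intermediate
13 | methyl (1S,5S,6R,8aS)-1,5,6-trimethyl-5-(prop-2-en-1-yl)-1,2,3,5,6,7,8,8a-octahydronaphthalene-1-carboxylate | C=CC[C@]1(C)C2=CCC[C@](C)(C(=O)OC)[C@H]2CC[C@H]1C | intermediate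
14 | methyl (1S,5S,6R,8aS)-5-(3-hydroxypropyl)-1,5,6-trimethyl-1,2,3,5,6,7,8,8a-octahydronaphthalene-1-carboxylate | OCCC[C@]1(C)C2=CCC[C@](C)(C(=O)OC)[C@H]2CC[C@H]1C | intermediate
15 | methyl (1S,5S,6R,8aS)-1,5,6-trimethyl-5-(3-oxopropyl)-1,2,3,5,6,7,8,8a-octahydronaphthalene-1-carboxylate | O=CCC[C@]1(C)C2=CCC[C@](C)(C(=O)OC)[C@H]2CC[C@H]1C | intermediate
16 | methyl (1S,5S,6R,8aS)-5-(but-3-yn-1-yl)-1,5,6-trimethyl-1,2,3,5,6,7,8,8a-octahydronaphthalene-1-carboxylate | C#CCC[C@]1(C)C2=CCC[C@](C)(C(=O)OC)[C@H]2CC[C@H]1C | intermediate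
17 | methyl (1S,5S,6R,8aS)-5-[(3E)-5-hydroxy-3-methylpent-3-en-1-yl]-1,5,6-trimethyl-1,2,3,5,6,7,8,8a-octahydronaphthalene-1-carboxylate | OC/C=C(\C)CC[C@]1(C)C2=CCC[C@](C)(C(=O)OC)[C@H]2CC[C@H]1C | intermediate
18 | methyl (1S,5S,6R,8aS)-5-{2-[(2R,3R)-3-(hydroxymethyl)-2-methyloxiran-2-yl]ethyl}-1,5,6-trimethyl-1,2,3,5,6,7,8,8a-octahydronaphthalene-1-carboxylate | OC[C@H]1O[C@]1(C)CC[C@]2(C)C3=CCC[C@](C)(C(=O)OC)[C@H]3CC[C@H]2C | intermediate
19 | methyl (1S,5S,6R,8aS)-5-[(3S,4R)-3,4,5-trihydroxy-3-methylpentyl]-1,5,6-trimethyl-1,2,3,5,6,7,8,8a-octahydronaphthalene-1-carboxylate | OC[C@@H](O)[C@@](C)(O)CC[C@]1(C)C2=CCC[C@](C)(C(=O)OC)[C@H]2CC[C@H]1C | intermediate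
20 | (1S,5S,6R,8aS)-5-[(3S,4R)-3,4,5-trihydroxy-3-methylpentyl]-1,5,6-trimethyl-1,2,3,5,6,7,8,8a-octahydronaphthalene-1-carboxylic acid | OC[C@@H](O)[C@@](C)(O)CC[C@]1(C)C2=CCC[C@](C)(C(=O)O)[C@H]2CC[C@H]1C | intermediate
21 | (1S,5S,6R,8aS)-5-[(3S,4R)-4,5-bis(acetyloxy)-3-hydroxy-3-methylpentyl]-1,5,6-trimethyl-1,2,3,5,6,7,8,8a-octahydronaphthalene-1-carboxylic acid | CC(=O)OC[C@@H](OC(C)=O)[C@@](C)(O)CC[C@]1(C)C2=CCC[C@](C)(C(=O)O)[C@H]2CC[C@H]1C | target

**Totals**

Total step count: 14. Longest linear sequence: 13 steps (steps 1–3 and 5–14, from compound 1); step 4 is a one-step side branch.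

**Steps most likely to fail**

1. Step 5 (proposed new method). What may go wrong: poor facial selectivity at C5 under counteranion control, or proton loss from the allyl cation instead of ring closure. The fallback uses known chemistry, sets out from 5 and 8 and comes back at 11. A Ti(OiPr)4/(S)-1,1′-bi-2-naphthol-catalysed vinylogous Mukaiyama aldol addition of 8 to 5, followed by acidic desilylation, would give methyl (5S)-5-[(5R,6S)-5,6-dimethyl-6-(prop-2-en-1-yl)cyclohex-1-en-1-yl]-5-hydroxy-2-methyl-3-oxopentanoate F1. ClCO2Me/pyridine would convert it into the allylic methyl carbonate, methyl (5S)-5-[(5R,6S)-5,6-dimethyl-6-(prop-2-en-1-yl)cyclohex-1-en-1-yl]-5-[(methoxycarbonyl)oxy]-2-methyl-3-oxopentanoate F2. Pd(PPh3)4 in THF would ionise the carbonate anti to palladium, and the keto ester enolate would attack C5 anti to palladium (Tsuji–Trost, net syn SN2′), so the catalyst-set carbinol configuration is relayed to C5 and the chelated enolate in a chair-like closure sets C4. The resulting 10 is reduced with NaBH4 to 11.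

2. Step 11. What may go wrong: attack of n-BuLi on the methyl ester during aluminate formation, and incomplete capture of formaldehyde. The fallback sets out from 16 and comes back at 17. The same carboalumination is quenched with iodine to give methyl (1S,5S,6R,8aS)-5-[(3E)-4-iodo-3-methylbut-3-en-1-yl]-1,5,6-trimethyl-1,2,3,5,6,7,8,8a-octahydronaphthalene-1-carboxylate F3. A Stille coupling of F3 with Bu3SnCH2OH and Pd(PPh3)4 then brings in C15 as the hydroxymethyl group without any organolithium.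

3. Step 13. What may go wrong: loss of stereochemical integrity at the tertiary C13 through an SN1 pathway, or competing opening at C14. The fallback sets out from 18 and comes back at 20. Ti(OiPr)4-mediated opening of the epoxy alcohol with benzoic acid (delivery within the titanium alkoxide, C-3 selective, inversion) would give methyl (1S,5S,6R,8aS)-5-[(3S,4R)-3-(benzoyloxy)-4,5-dihydroxy-3-methylpentyl]-1,5,6-trimethyl-1,2,3,5,6,7,8,8a-octahydronaphthalene-1-carboxylate F4. KOH in aqueous methanol then cleaves the benzoate and the methyl ester to give 20.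

**Further compounds**

F1 | step 5 | methyl (5S)-5-[(5R,6S)-5,6-dimethyl-6-(prop-2-en-1-yl)cyclohex-1-en-1-yl]-5-hydroxy-2-methyl-3-oxopentanoate | C=CC[C@]1(C)C(=CCC[C@H]1C)[C@@H](O)CC(=O)C(C)C(=O)OC
F2 | step 5 | methyl (5S)-5-[(5R,6S)-5,6-dimethyl-6-(prop-2-en-1-yl)cyclohex-1-en-1-yl]-5-[(methoxycarbonyl)oxy]-2-methyl-3-oxopentanoate | C=CC[C@]1(C)C(=CCC[C@H]1C)[C@@H](OC(=O)OC)CC(=O)C(C)C(=O)OC
F3 | step 11 | methyl (1S,5S,6R,8aS)-5-[(3E)-4-iodo-3-methylbut-3-en-1-yl]-1,5,6-trimethyl-1,2,3,5,6,7,8,8a-octahydronaphthalene-1-carboxylate | I/C=C(\C)CC[C@]1(C)C2=CCC[C@](C)(C(=O)OC)[C@H]2CC[C@H]1C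
F4 | step 13 | methyl (1S,5S,6R,8aS)-5-[(3S,4R)-3-(benzoyloxy)-4,5-dihydroxy-3-methylpentyl]-1,5,6-trimethyl-1,2,3,5,6,7,8,8a-octahydronaphthalene-1-carboxylate | OC[C@@H](O)[C@@](C)(OC(=O)c1ccccc1)CC[C@]2(C)C3=CCC[C@](C)(C(=O)OC)[C@H]3CC[C@H]2C
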